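The runs were computed from invented constants; noise was put on by code.

Count what each reacted electrophile costs before you look at the clock.

in all of them: electrophile 13 mM

| charge | nucleophile | free base | remark | time |
|---|---|---|---|---|
| eta | 26 mM | 4.2 mM | run made earlier |  |
| alpha | 26 mM | 5.2 mM | run made earlier |  |
| zeta | 26 mM | 5.4 mM | run made earlier |  |
| winter | 26.0 mM | 3.90 mM |  | 30 min |
| summer | 26.0 mM | 5.80 mM |  | 30 min |

| run | time / min | electrophile / % | target / % |
|---|---|---|---|
| eta | 1.33 | 44.9 | 53.1 |
| eta | 2.50 | 28.8 | 67.2 |
| eta | 4.00 | 20.4 | 75.7 |
| eta | 8.00 | 10.4 | 82.6 |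
| eta | 15.0 | 3.9 | 86.7 |
| alpha | 1.33 | 44.7 | 52.6 |
| alpha | 2.50 | 29.8 | 67.1 |
| alpha | 4.00 | 19.4 | 75.3 |
| alpha | 8.00 | 9.0 | 82.5 |
| alpha | 15.0 | 4.0 | 86.4 |
| zeta | 3.00 | 26.5 | 70.4 |
| zeta | 6.00 | 14.0 | 80.7 |
| zeta | 10.0 | 7.3 | 84.6 |
| zeta | 12.0 | 5.0 | 85.7 |
| zeta | 15.0 | 2.9 | 85.2 |

(readings scatter by 0.5 percentage points)

- the numbers in the tables scatter by 0.5 percentage points (one standard deviation)

- part of the electrophile that has reacted at the end, winter
- part of the electrophile that has reacted at the end, summer
- what raising the concentration of free base from its lowest to its highest value here does to the part of the electrophile that has reacted (changes below 5 percentage points count as none) (no change / it falls / it rises)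

Does the electrophile decay like a single first-order lag? No: in the eta run its time constant reads 1.66 min up to the first reading and 7.14 min between the last two, a stretch of 4.30. A cost of one nucleophile per electrophile gives a stretch of 2.00 at full reaction, less than that reading. So I take the cost as two: one nucleophile reacts, and the acid set free, captured at once, takes a second nucleophile or a free base.

Is there enough for that? Summer has a cover C of 1.22, that is, nucleophile plus free base charged over twice the electrophile charged, and winter has 1.15. Both exceed 1, so I expect the electrophile to be the limiting reagent, with a slowing tail and no stall.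

How far does that tail get? Carrying 7.14 min from the 3.9% of eta at 15.0 min on to 30 min gives me 99.5% reacted. Eta and alpha, with 4.2 mM and 5.2 mM of free base, read 3.9% and 4.0% at that time, so I use this figure for both flasks and expect no trend.

The forecast gives 99% for winter, 99.6% for summer and no change: “Nucleophile is in excess, so there is no hard stall, only a slowing tail.” It separates the two flasks, where I do not.

The simulation gives 99.4% for winter, 99.5% for summer and no change, a change of 0.071 percentage points.

    electrophile + nucleophile → acid set free + target (k = 0.562 L mol⁻¹ s⁻¹)
    nucleophile + acid set free ⇌ protonated nucleophile, settled at all times (K = 15700 L mol⁻¹)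
    acid set free + free base ⇌ salt of the base, settled at all times (K = 610 L mol⁻¹)
    electrophile + target → side product (k = 0.0410 L mol⁻¹ s⁻¹)

In summer, the target-forming step has half its turnover up to 30 min done by 1.01 min, and the side-product step by 4.67 min. At 30.0 min in summer the acid stands as 11.1 mM of protonated nucleophile, 0.809 mM of salt of the base and 0.266 mM of acid set free, with 86.1% of the free base still free. Summer's C is 1.22; at 20.2 mM of nucleophile, where its answer has moved by 5 points, C is 0.999. A neighbour of summer, the same flask with 10 mM of nucleophile, has C of 0.608, and at 30.0 min its nucleophile stands at 1.7% of its charge with 33% of the electrophile left.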